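## The problem

Compound 29 is a heptaphenol in which two trans-2,3-diaryl-2,3-dihydrobenzofurans are held together by a single C(sp3)–C(sp2) bond. This bond runs from C3 of the ring B dihydrobenzofuran (O1, C2, C3) to C5' of ring C, the benzo ring of the second dihydrobenzofuran (O1', C2', C3'). Ring B carries an (E)-4-hydroxystyryl arm (ring A) on C4, next to the crowded C3, and a hydroxyl on C6. C2 bears the 4-hydroxyphenyl ring D, C3' the resorcinol ring E, C2' the 4-hydroxyphenyl ring F, and C7' a hydroxyl.

The four stereocentres form two vicinal pairs, (2S,3S) and (2'R,3'R). Within a pair the trans arrangement is the stable one, so one centre can set its neighbour. The pairs are separated by an aromatic ring and have opposite absolute sense, so each needs its own source of chirality.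

The molecule tolerates little. The stilbene excludes hydrogenolysis. The benzylic C2–O1 and C2'–O1' bonds ionise in strong acid once the para oxygen is free and open through a quinone methide in hot base. The free phenols are easily oxidised.

The enabling feature is that O1, C2 with ring D in the S configuration, C3 and ring B with its C6 oxygen are the atoms of (S)-naringenin (1) without its carbonyl carbon. The flavanone 7-oxygen lies where the C6 hydroxyl is, and the 5-oxygen lies where the styryl arm is attached. A shift of ring B from the carbonyl carbon to C3 therefore converts the natural product into this dihydrobenzofuran with C2 untouched. The extruded carbon is left as a carboxyl group on C3, the atom that must later be bonded to ring C.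

## Retrosynthesis

**Unmasking.** Target 29 is taken back to phenol 28, its hexabenzyl ether, and 28 to the ring D tosylate 27. Only protecting-group C–O and S–O bonds are cut. Benzyl is chosen for six oxygens because it survives the acid, oxidant, bases and organometallics of the route and can be removed by BCl3 with a cation scavenger without touching the alkene. The seventh oxygen stays a tosylate because the key step needs ring D electron-poor. It is removed first, while every other phenol is still capped. The forward steps must not ionise the two benzylic C–O bonds.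

**The bond between the halves.** Compound 27 is cut at C3–C5' into the redox-active ester 12 and the aryl bromide 24, which is used as arylzinc 26. Cutting inside the ring B dihydrobenzofuran instead (C2–C3 or O1–C2) would mean creating both of its centres late, on a substrate that already holds the other half. The C3–C5' cut is the only one that gives two halves of similar size, each with one pair of centres. The carboxyl group on C3 is the handle: decarboxylation gives a C3 radical, nickel joins it to the aryl group, and the C2 aryl group should direct the new bond trans. The forward step must capture a hindered benzylic radical and leave tosylate, stilbene and benzyl ethers alone.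

**The styryl arm.** Ester 12 comes from acid 11, and 11 from methyl ester 10. Compound 10 is cut at the C4–vinyl bond into triflate 7 and alkenylboronate 9, which comes from alkyne 8 by hydroboration. The cut sits here because the triflate is the flavanone 5-oxygen in activated form. It has to be spent before the nickel step, which it would not survive. The forward coupling must pick the triflate over the tosylate and keep the E geometry.

**Key disconnection.** Ester 7 is taken back to flavanone 4 by reinserting the ester carbon between C3 and C3a. In the forward sense the C4–C4a bond of the flavanone breaks and C3–C3a forms. Closing the five-membered ring through O1–C2, or by a (4+1) union, would have to create C2. This rearrangement never touches it. Compound 4 is a protected natural product. The forward reaction must make ring B migrate rather than ring D and must keep C2 intact in acid.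

**Protection of the flavanone.** Compound 4 comes from 3, 3 from 2, and 2 from 1 by three O-functionalisations ordered by acidity: benzyl on the 7-hydroxyl, tosyl on the 4'-hydroxyl, triflyl on the chelated 5-hydroxyl. All are run without strong base so that the flavanone neither opens nor racemises.

**The ring C half.** Bromide 24 is the C2' epimer of the cis compound 23. Compound 23 is cut at C2'–C3' to the diaryldiazomethane 22, which goes back to hydrazone 21, ketone 20 and carbinol 19. Carbinol 19 is cut at the C3'–ring E bond into aldehyde 16 and Grignard reagent 18, made from bromide 17. Aldehyde 16 comes from phenol 14 and chloride 15, and 14 from 13. Carbene insertion into the benzylic ether CH2 is a catalytic, enantioselective entry to 2,3-diaryl dihydrobenzofurans that tolerates the aryl bromide needed for 26. Its price is the cis ring, which acid corrects at C2' with C3' as the fixed reference.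

## Roads not taken

**Alternative 1:** The cut lies inside the ring C dihydrobenzofuran, at C2'–ring F and C3'–C3a'. In the forward step the aryllithium A4 adds to boron of the ring E alkenylboronate A2. Pd(OAc)2 with a chiral bisphosphine then couples the ate complex with the ring C bromide A3: ring F shifts from boron to C2' while ring C is delivered to C3' from the opposite face, giving boronate A1.

- Merits: both centres of this half come from catalyst control in one three-component step, from achiral pieces, without diazo chemistry and without passing through a cis ring. For the carbon skeleton of this half it is shorter than steps 9 to 14 of the chosen route.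
- Weak points: β-aryl alkenylboronates with pinacol on boron are reluctant partners in this metallate shift, and A3 is flanked by an ortho acetal ether. The anti addition also puts boron on C2' where the ring oxygen must end up. Oxidation with retention followed by SN2 closure would therefore give the cis ring, so closure has to go through the benzylic cation, the same ionisation that step 15 relies on. Oxidation, two deprotections and ring closure still follow.
- Comparison: for this half Alternative 1 is arguably the better construction. It is silent on the other half: the aldehyde of ring C would still have to be grown into C3 with two new centres. The chosen plan sets against it a strategic step that solves that harder, more crowded half, with C2 bought and C3 relayed, and a union of the halves in one bond-forming step.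

**Alternative 2:** The cut is O1'–C2'. In the forward step DDQ abstracts hydride from the 4-benzyloxybenzyl CH2 of phenol A6, and the ortho phenol of ring C traps the cation to give aldehyde A5.

- Merits: the closure is biomimetic, needs no metal, and gives the trans ring directly under the control of C3' alone. The chosen route needs an insertion and then an epimerisation (steps 14 and 15) for the same result, so here Alternative 2 is better.
- Weak points: the whole stereochemical burden moves to C3' of A6, a methine between two aryl groups of similar size for which no short catalytic entry is evident. DDQ also meets a phenol whose ortho C3'–H is doubly benzylic, so oxidation through the ortho-quinone methide could erase the only stereocentre. The ring B half is again left open.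
- Comparison: the chosen plan sets against the simpler closure a precedented catalytic control of C3' by carbene insertion and a chiral-pool source for the other half.

**Alternative 3:** The cut is C2–C3 and C2–O1 of the ring B dihydrobenzofuran, made last. In the forward step Cs2CO3 releases the ortho-quinone methide of ring B from sulfone A8, which already holds the ring C half. A sulfonium ylide built on a chiral sulfide delivers the carbon that carries ring D, bonding first to C3 and then to the phenoxide oxygen, to give A7. Counting the benzyl groups, A7 is the hepta-O-benzyl ether of 29.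

- Merits: this is the most convergent end. It forms two bonds and a ring at once, is trans-selective, and uses uniform benzyl protection, so one deprotection follows and no sulfonate, ester or redox-active ester is handled. At the end it is shorter than steps 6 to 8 and 16 to 18.
- Weak points: both centres of this ring are new and must be set absolutely by the ylide reagent alone, since the centres of the other half are too remote to help and may oppose it. Enantioselective (4+1) reactions of benzyl-type ylides with such quinone methides are little developed. This quinone methide carries the bulky ring C on its exocyclic carbon and the styryl arm next to it, so dimerisation or capture by other nucleophiles may outrun the ylide.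
- Comparison: the chosen plan is longer at the end, but its stereochemistry in this ring is not a wager: C2 comes from naringenin and C3 is relayed from it.

Key step: step 4

Assumption: (S)-naringenin of high enantiomeric purity is used (its ee is checked first), and Rh2(R-PTAD)4 is assumed to give the 3R series in step 14; if it gives 3S, the mirror-image catalyst Rh2(S-PTAD)4 is used.

## Route

Step 1
Reactants: 1 (S)-naringenin
Product: 2 (2S)-7-(benzyloxy)-5-hydroxy-2-(4-hydroxyphenyl)chroman-4-one
Conditions: BnOH (1.05 equiv), PPh3, DIAD, THF, 0 °C to rt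
Reagents that add atoms: benzyl alcohol, OCc1ccccc1
Why: Mitsunobu etherification: the 7-hydroxyl, para to the carbonyl, is the most acidic phenol and is the one alkylated, while the 5-hydroxyl is locked in the chelate and the 4'-hydroxyl is less acidic. No free base is present, so the flavanone should neither open to the chalcone nor racemise.

Step 2
Reactants: 2 (2S)-7-(benzyloxy)-5-hydroxy-2-(4-hydroxyphenyl)chroman-4-one
Product: 3 4-[(2S)-7-(benzyloxy)-5-hydroxy-4-oxochroman-2-yl]phenyl 4-methylbenzenesulfonate
Conditions: TsCl (1.1 equiv), pyridine, CH2Cl2, 0 °C to rt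
Reagents that add atoms: 4-toluenesulfonyl chloride, Cc1ccc(S(=O)(=O)Cl)cc1
Why: Sulfonylation of the only free phenol; the chelated 5-hydroxyl does not react. The tosylate makes ring D electron-poor for step 4 and blocks the para oxygen that would otherwise assist opening of the C2–O1 bond.

Step 3
Reactants: 3 4-[(2S)-7-(benzyloxy)-5-hydroxy-4-oxochroman-2-yl]phenyl 4-methylbenzenesulfonate
Product: 4 (2S)-7-(benzyloxy)-4-oxo-2-[4-(tosyloxy)phenyl]chroman-5-yl trifluoromethanesulfonate
Conditions: Tf2O (1.2 equiv), pyridine, CH2Cl2, −20 to 0 °C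
Reagents that add atoms: trifluoromethanesulfonic anhydride, O=S(=O)(OS(=O)(=O)C(F)(F)F)C(F)(F)F
Why: Triflation of the hydrogen-bonded 5-hydroxyl needs the strong electrophile Tf2O; pyridine at low temperature is too weak a base to open the flavanone. The triflate removes the chelate, which eases ketal formation in step 4, and is the later coupling handle.

Step 4
Reactants: 4 (2S)-7-(benzyloxy)-4-oxo-2-[4-(tosyloxy)phenyl]chroman-5-yl trifluoromethanesulfonate
Product: 7 methyl (2S,3S)-6-(benzyloxy)-2-[4-(tosyloxy)phenyl]-4-(triflyloxy)-2,3-dihydrobenzofuran-3-carboxylate, via methyl enol ether 5 (not isolated), via C3 iodane 6 (not isolated)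
Conditions: PhI(OAc)2 (1.3 equiv), conc. H2SO4 (0.5 equiv), HC(OMe)3, rt; aq. NaHCO3
Reagents that add atoms: trimethyl orthoformate, COC(OC)OC; water (work-up), O
Why: Acid and orthoformate convert the ketone into its dimethyl ketal and the methyl enol ether 5; the trivalent iodine electrophile attacks C3 of 5 on the face opposite the equatorial C2 aryl group, and methanol caps the oxocarbenium ion to give iodane 6. In the trans-diequatorial conformer of 6 the C3–I bond is antiperiplanar to the C4–C4a ring bond, so the ipso carbon of ring B bridges to C3 (phenonium-type, formally a 3-exo attack of the arene on C3) as iodobenzene leaves; C4–C4a breaks, C3–C3a forms and the pyranone contracts to the dihydrofuran, the ring being closed by a 1,2-aryl shift and not by a bond to oxygen. The dimethoxycarbenium ion left on the old carbonyl carbon collapses to the methyl ester on work-up. This is the known oxidative ring contraction of flavanones to methyl trans-2-aryl-2,3-dihydrobenzofuran-3-carboxylates with PhI(OAc)2 or Tl(NO3)3 in trimethyl orthoformate, here applied to a 5-triflate of an enantiopure flavanone. The new C3 centre is set by C2: anti iodination followed by inversion at C3 places the ester trans to the aryl group, which is also the stable arrangement, giving (2S,3S). C2 keeps its configuration because the C2–O1 bond is never broken. The step needs ring B to migrate rather than ring D (isoflavone) and needs substitution or elimination at C3 (3-methoxyflavanone, flavone) to stay minor; the O1 and 7-benzyloxy donors ortho and para to the migrating carbon, the equatorial leaving group and the electron-poor tosyloxyphenyl ring, which also resists acid ionisation at C2, are there to secure this.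

Step 5
Reactants: 8 1-(benzyloxy)-4-ethynylbenzene
Product: 9 (E)-2-[4-(benzyloxy)styryl]-4,4,5,5-tetramethyl-1,3,2-dioxaborolane
Conditions: HBpin (1.1 equiv), Cp2Zr(H)Cl (5 mol %), Et3N (10 mol %), neat, 60 °C
Reagents that add atoms: pinacolborane, B1OC(C)(C)C(C)(C)O1
Why: Zirconium-catalysed hydroboration of a terminal alkyne: syn addition with boron on the terminal carbon gives the E alkenylboronate only.

Step 6
Reactants: 7 methyl (2S,3S)-6-(benzyloxy)-2-[4-(tosyloxy)phenyl]-4-(triflyloxy)-2,3-dihydrobenzofuran-3-carboxylate; 9 (E)-2-[4-(benzyloxy)styryl]-4,4,5,5-tetramethyl-1,3,2-dioxaborolane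
Product: 10 methyl (2S,3S)-6-(benzyloxy)-4-[(E)-4-(benzyloxy)styryl]-2-[4-(tosyloxy)phenyl]-2,3-dihydrobenzofuran-3-carboxylate
Conditions: Pd(PPh3)4 (5 mol %), K3PO4 (3 equiv), 1,4-dioxane/H2O (10:1), 80 °C
Reagents that add atoms: none
Why: Suzuki–Miyaura coupling: zerovalent palladium with PPh3 inserts into the aryl triflate but not into the aryl tosylate, and the alkenyl group is transferred with retention of the E geometry. The trans ester is the stable epimer, so the mild base cannot damage C3.

Step 7
Reactants: 10 methyl (2S,3S)-6-(benzyloxy)-4-[(E)-4-(benzyloxy)styryl]-2-[4-(tosyloxy)phenyl]-2,3-dihydrobenzofuran-3-carboxylate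
Product: 11 (2S,3S)-6-(benzyloxy)-4-[(E)-4-(benzyloxy)styryl]-2-[4-(tosyloxy)phenyl]-2,3-dihydrobenzofuran-3-carboxylic acid
Conditions: Me3SnOH (5 equiv), ClCH2CH2Cl, 80 °C; then 1 M HCl
Reagents that add atoms: trimethyltin hydroxide, C[Sn](C)(C)O
Why: Me3SnOH cleaves the methyl ester under near-neutral conditions (tin-mediated ester hydrolysis), which avoids hydroxide that could attack the tosylate or enolise the ester and expel O1.

Step 8
Reactants: 11 (2S,3S)-6-(benzyloxy)-4-[(E)-4-(benzyloxy)styryl]-2-[4-(tosyloxy)phenyl]-2,3-dihydrobenzofuran-3-carboxylic acid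
Product: 12 1,3-dioxoisoindolin-2-yl (2S,3S)-6-(benzyloxy)-4-[(E)-4-(benzyloxy)styryl]-2-[4-(tosyloxy)phenyl]-2,3-dihydrobenzofuran-3-carboxylate
Conditions: N-hydroxyphthalimide (1.1 equiv), DIC (1.1 equiv), DMAP (10 mol %), CH2Cl2, rt
Reagents that add atoms: N-hydroxyphthalimide, O=C1c2ccccc2C(=O)N1O
Why: Carbodiimide (Steglich-type) esterification gives the N-acyloxyphthalimide, the redox-active ester needed for decarboxylative coupling; no stereocentre is affected.

Step 9
Reactants: 13 5-bromo-2,3-dihydroxybenzaldehyde
Product: 14 3-(benzyloxy)-5-bromo-2-hydroxybenzaldehyde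
Conditions: NaH (2.2 equiv), DMSO, rt; BnBr (1.0 equiv), rt; then 1 M HCl
Reagents that add atoms: benzyl bromide, BrCc1ccccc1
Why: Dianion alkylation (Williamson ether synthesis): the 2-phenoxide is conjugated with the aldehyde, so the more basic 3-phenoxide of the dianion is benzylated selectively.

Step 10
Reactants: 14 3-(benzyloxy)-5-bromo-2-hydroxybenzaldehyde; 15 4-(benzyloxy)benzyl chloride
Product: 16 3-(benzyloxy)-2-{[4-(benzyloxy)benzyl]oxy}-5-bromobenzaldehyde
Conditions: K2CO3 (2 equiv), KI (10 mol %), DMF, 60 °C
Reagents that add atoms: none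
Why: Williamson ether synthesis at the remaining phenol; it places the benzylic CH2 that becomes C2' next to the future carbene carbon.

Step 11
Reactants: 16 3-(benzyloxy)-2-{[4-(benzyloxy)benzyl]oxy}-5-bromobenzaldehyde; 17 1,3-bis(benzyloxy)-5-bromobenzene
Product: 19 racemic {3-(benzyloxy)-2-[(4-benzyloxybenzyl)oxy]-5-bromophenyl}[3,5-bis(benzyloxy)phenyl]methanol, via Grignard reagent 18 (not isolated)
Conditions: 17, Mg, THF, 40 °C; then 16, THF, −20 to 0 °C; aq. NH4Cl
Reagents that add atoms: none
Why: Grignard addition to the aldehyde forms the C3'–ring E bond; at low temperature the aryl bromide of 16 does not exchange. The carbinol centre is racemic and is removed in step 12.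

Step 12
Reactants: 19 racemic {3-(benzyloxy)-2-[(4-benzyloxybenzyl)oxy]-5-bromophenyl}[3,5-bis(benzyloxy)phenyl]methanol
Product: 20 {3-(benzyloxy)-2-[(4-benzyloxybenzyl)oxy]-5-bromophenyl}[3,5-bis(benzyloxy)phenyl]methanone
Conditions: MnO2 (10 equiv), CH2Cl2, rt
Reagents that add atoms: none
Why: Oxidation of a doubly benzylic alcohol to the diaryl ketone with MnO2; ethers and the aryl bromide are inert.

Step 13
Reactants: 20 {3-(benzyloxy)-2-[(4-benzyloxybenzyl)oxy]-5-bromophenyl}[3,5-bis(benzyloxy)phenyl]methanone
Product: 21 hydrazone of 20 (E/Z mixture)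
Conditions: N2H4·H2O (10 equiv), AcOH (cat.), EtOH, 80 °C
Reagents that add atoms: hydrazine, NN
Why: Condensation of the diaryl ketone with hydrazine gives the free hydrazone, the storable precursor of the diazo compound.

Step 14
Reactants: 21 hydrazone of 20 (E/Z mixture)
Product: 23 (2S,3R)-7-(benzyloxy)-2-[4-(benzyloxy)phenyl]-3-[3,5-bis(benzyloxy)phenyl]-5-bromo-2,3-dihydrobenzofuran (cis), via diaryldiazomethane 22 (not isolated)
Conditions: MnO2 (8 equiv), CH2Cl2, 0 °C, filter; Rh2(R-PTAD)4 (1 mol %), CH2Cl2, 0 °C
Reagents that add atoms: none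
Why: Dehydrogenation of the hydrazone gives diazo compound 22; the dirhodium carboxylate forms a donor/donor carbene that inserts into the ether CH2 five atoms away (1,5 C–H insertion, five-membered ring), forming C2'–C3'. The chiral phthalimido-carboxylate ligands set C3', and the concerted insertion delivers the cis ring. This is the known enantioselective insertion of diaryl carbenes into benzylic ether C–H bonds, which tolerates aryl bromides.

Step 15
Reactants: 23 (2S,3R)-7-(benzyloxy)-2-[4-(benzyloxy)phenyl]-3-[3,5-bis(benzyloxy)phenyl]-5-bromo-2,3-dihydrobenzofuran (cis)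
Product: 24 (2R,3R)-7-(benzyloxy)-2-[4-(benzyloxy)phenyl]-3-[3,5-bis(benzyloxy)phenyl]-5-bromo-2,3-dihydrobenzofuran (trans)
Conditions: CF3CO2H (10 equiv), CH2Cl2 (0.02 M), 0 °C to rt
Reagents that add atoms: none
Why: Acid reversibly ionises the C2'–O1' bond to a 4-benzyloxybenzyl cation held next to the ring C phenol, and reclosure (SN1) should give the more stable trans ring. C3' is not touched and so fixes the absolute configuration as (2R,3R); the reaction type is the acid-mediated cis-to-trans equilibration of 2-(4-alkoxyphenyl)dihydrobenzofurans.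

Step 16
Reactants: 24 (2R,3R)-7-(benzyloxy)-2-[4-(benzyloxy)phenyl]-3-[3,5-bis(benzyloxy)phenyl]-5-bromo-2,3-dihydrobenzofuran (trans); 12 1,3-dioxoisoindolin-2-yl (2S,3S)-6-(benzyloxy)-4-[(E)-4-(benzyloxy)styryl]-2-[4-(tosyloxy)phenyl]-2,3-dihydrobenzofuran-3-carboxylate
Product: 27 4-[(2S,3S)-6-(benzyloxy)-4-[(E)-4-(benzyloxy)styryl]-3-{(2R,3R)-7-(benzyloxy)-2-[4-(benzyloxy)phenyl]-3-[3,5-bis(benzyloxy)phenyl]-2,3-dihydrobenzofuran-5-yl}-2,3-dihydrobenzofuran-2-yl]phenyl 4-methylbenzenesulfonate, via aryllithium 25 (not isolated), via arylzinc chloride 26 (not isolated)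
Conditions: 24 (1.5 equiv), n-BuLi, THF, −78 °C; ZnCl2, THF, −78 °C to rt; then 12 (1.0 equiv), NiCl2·glyme (20 mol %), 4,4'-di-tert-butyl-2,2'-bipyridine (40 mol %), THF/DMF, rt
Reagents that add atoms: none
Why: Bromine–lithium exchange and transmetalation give arylzinc 26; the nickel-catalysed decarboxylative Negishi-type arylation of the redox-active ester proceeds by electron transfer, loss of CO2 and phthalimide, capture of the C3 benzylic radical by aryl-nickel and reductive elimination. The planar C3 radical should be attacked on the face away from the C2 aryl group, which sets (3S) trans to C2; the centres of 26 are not involved. Bipyridine-ligated nickel at room temperature should leave the aryl tosylate alone, and cyclisation of the radical onto the styryl group would be a disfavoured 5-endo closure.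

Step 17
Reactants: 27 4-[(2S,3S)-6-(benzyloxy)-4-[(E)-4-(benzyloxy)styryl]-3-{(2R,3R)-7-(benzyloxy)-2-[4-(benzyloxy)phenyl]-3-[3,5-bis(benzyloxy)phenyl]-2,3-dihydrobenzofuran-5-yl}-2,3-dihydrobenzofuran-2-yl]phenyl 4-methylbenzenesulfonate
Product: 28 4-[(2S,3S)-6-(benzyloxy)-4-[(E)-4-(benzyloxy)styryl]-3-{(2R,3R)-7-(benzyloxy)-2-[4-(benzyloxy)phenyl]-3-[3,5-bis(benzyloxy)phenyl]-2,3-dihydrobenzofuran-5-yl}-2,3-dihydrobenzofuran-2-yl]phenol
Conditions: KOH (10 equiv), MeOH/THF (1:1), 55 °C, argon; aq. NH4Cl
Reagents that add atoms: none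
Why: Hydroxide attacks sulfur of the aryl sulfonate and releases the ring D phenoxide (sulfonate ester hydrolysis). All other phenols are benzyl ethers, so only one phenoxide is present, and the temperature is kept well below that at which such phenoxides open the dihydrofuran ring.

Step 18
Reactants: 28 4-[(2S,3S)-6-(benzyloxy)-4-[(E)-4-(benzyloxy)styryl]-3-{(2R,3R)-7-(benzyloxy)-2-[4-(benzyloxy)phenyl]-3-[3,5-bis(benzyloxy)phenyl]-2,3-dihydrobenzofuran-5-yl}-2,3-dihydrobenzofuran-2-yl]phenol
Product: 29 (2S,3S)-3-[(2R,3R)-3-(3,5-dihydroxyphenyl)-7-hydroxy-2-(4-hydroxyphenyl)-2,3-dihydrobenzofuran-5-yl]-2-(4-hydroxyphenyl)-4-[(E)-2-(4-hydroxyphenyl)ethenyl]-2,3-dihydrobenzofuran-6-ol (CNP0172909.1)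
Conditions: BCl3 (1 M in CH2Cl2, 12 equiv), pentamethylbenzene (20 equiv), CH2Cl2, −78 °C; then MeOH/H2O
Reagents that add atoms: none
Why: BCl3 cleaves aryl benzyl ethers at −78 °C and pentamethylbenzene traps the benzyl cations (Lewis-acid debenzylation with a non-basic scavenger), so the stilbene, which excludes hydrogenolysis, and the two benzylic C–O bonds should survive. No stereocentre is touched.

## Compound list

1 | (S)-naringenin | O=C1C[C@@H](c2ccc(O)cc2)Oc2cc(O)cc(O)c12 | starting material
2 | (2S)-7-(benzyloxy)-5-hydroxy-2-(4-hydroxyphenyl)chroman-4-one | O=C1C[C@@H](c2ccc(O)cc2)Oc2cc(OCc3ccccc3)cc(O)c12 | intermediate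
3 | 4-[(2S)-7-(benzyloxy)-5-hydroxy-4-oxochroman-2-yl]phenyl 4-methylbenzenesulfonate | O=C1C[C@@H](c2ccc(OS(=O)(=O)c3ccc(C)cc3)cc2)Oc2cc(OCc3ccccc3)cc(O)c12 | intermediate
4 | (2S)-7-(benzyloxy)-4-oxo-2-[4-(tosyloxy)phenyl]chroman-5-yl trifluoromethanesulfonate | O=C1C[C@@H](c2ccc(OS(=O)(=O)c3ccc(C)cc3)cc2)Oc2cc(OCc3ccccc3)cc(OS(=O)(=O)C(F)(F)F)c12 | intermediate
5 | (2S)-7-(benzyloxy)-4-methoxy-2-[4-(tosyloxy)phenyl]-2H-chromen-5-yl trifluoromethanesulfonate (methyl enol ether, not isolated) | COC1=C[C@@H](c2ccc(OS(=O)(=O)c3ccc(C)cc3)cc2)Oc2cc(OCc3ccccc3)cc(OS(=O)(=O)C(F)(F)F)c12 | intermediate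
6 | (2R,3R)-3-[acetoxy(phenyl)iodanyl]-7-(benzyloxy)-4,4-dimethoxy-2-[4-(tosyloxy)phenyl]chroman-5-yl trifluoromethanesulfonate (iodine trans to the aryl group; C2 unchanged in space, the descriptor changes because iodine raises the rank of C3; not isolated) | COC1(OC)[C@H](I(OC(C)=O)c2ccccc2)[C@@H](c2ccc(OS(=O)(=O)c3ccc(C)cc3)cc2)Oc2cc(OCc3ccccc3)cc(OS(=O)(=O)C(F)(F)F)c12 | intermediate
7 | methyl (2S,3S)-6-(benzyloxy)-2-[4-(tosyloxy)phenyl]-4-(triflyloxy)-2,3-dihydrobenzofuran-3-carboxylate | FC(F)(F)S(=O)(=O)Oc1cc(OCc2ccccc2)cc2c1[C@H](C(=O)OC)[C@@H](c1ccc(OS(=O)(=O)c3ccc(C)cc3)cc1)O2 | intermediate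
8 | 1-(benzyloxy)-4-ethynylbenzene | C#Cc1ccc(OCc2ccccc2)cc1 | starting material
9 | (E)-2-[4-(benzyloxy)styryl]-4,4,5,5-tetramethyl-1,3,2-dioxaborolane | CC1(C)OB(/C=C/c2ccc(OCc3ccccc3)cc2)OC1(C)C | intermediate
10 | methyl (2S,3S)-6-(benzyloxy)-4-[(E)-4-(benzyloxy)styryl]-2-[4-(tosyloxy)phenyl]-2,3-dihydrobenzofuran-3-carboxylate | c1ccccc1COc1ccc(/C=C/c2cc(OCc3ccccc3)cc3c2[C@H](C(=O)OC)[C@@H](c2ccc(OS(=O)(=O)c4ccc(C)cc4)cc2)O3)cc1 | intermediate
11 | (2S,3S)-6-(benzyloxy)-4-[(E)-4-(benzyloxy)styryl]-2-[4-(tosyloxy)phenyl]-2,3-dihydrobenzofuran-3-carboxylic acid | c1ccccc1COc1ccc(/C=C/c2cc(OCc3ccccc3)cc3c2[C@H](C(=O)O)[C@@H](c2ccc(OS(=O)(=O)c4ccc(C)cc4)cc2)O3)cc1 | intermediate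
12 | 1,3-dioxoisoindolin-2-yl (2S,3S)-6-(benzyloxy)-4-[(E)-4-(benzyloxy)styryl]-2-[4-(tosyloxy)phenyl]-2,3-dihydrobenzofuran-3-carboxylate | c1ccccc1COc1ccc(/C=C/c2cc(OCc3ccccc3)cc3c2[C@H](C(=O)ON2C(=O)c4ccccc4C2=O)[C@@H](c2ccc(OS(=O)(=O)c4ccc(C)cc4)cc2)O3)cc1 | intermediate
13 | 5-bromo-2,3-dihydroxybenzaldehyde | O=Cc1cc(Br)cc(O)c1O | starting material
14 | 3-(benzyloxy)-5-bromo-2-hydroxybenzaldehyde | O=Cc1cc(Br)cc(OCc2ccccc2)c1O | intermediate
15 | 4-(benzyloxy)benzyl chloride | ClCc1ccc(OCc2ccccc2)cc1 | starting material
16 | 3-(benzyloxy)-2-{[4-(benzyloxy)benzyl]oxy}-5-bromobenzaldehyde | O=Cc1cc(Br)cc(OCc2ccccc2)c1OCc1ccc(OCc2ccccc2)cc1 | intermediate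
17 | 1,3-bis(benzyloxy)-5-bromobenzene | Brc1cc(OCc2ccccc2)cc(OCc2ccccc2)c1 | starting material
18 | [3,5-bis(benzyloxy)phenyl]magnesium bromide (not isolated) | Br[Mg]c1cc(OCc2ccccc2)cc(OCc2ccccc2)c1 | intermediate
19 | racemic {3-(benzyloxy)-2-[(4-benzyloxybenzyl)oxy]-5-bromophenyl}[3,5-bis(benzyloxy)phenyl]methanol | OC(c1cc(OCc2ccccc2)cc(OCc2ccccc2)c1)c1cc(Br)cc(OCc2ccccc2)c1OCc1ccc(OCc2ccccc2)cc1 | intermediate
20 | {3-(benzyloxy)-2-[(4-benzyloxybenzyl)oxy]-5-bromophenyl}[3,5-bis(benzyloxy)phenyl]methanone | O=C(c1cc(OCc2ccccc2)cc(OCc2ccccc2)c1)c1cc(Br)cc(OCc2ccccc2)c1OCc1ccc(OCc2ccccc2)cc1 | intermediate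
21 | hydrazone of 20 (E/Z mixture) | NN=C(c1cc(OCc2ccccc2)cc(OCc2ccccc2)c1)c1cc(Br)cc(OCc2ccccc2)c1OCc1ccc(OCc2ccccc2)cc1 | intermediate
22 | 1-(benzyloxy)-2-[(4-benzyloxybenzyl)oxy]-3-{[3,5-bis(benzyloxy)phenyl](diazo)methyl}-5-bromobenzene (not isolated) | [N-]=[N+]=C(c1cc(OCc2ccccc2)cc(OCc2ccccc2)c1)c1cc(Br)cc(OCc2ccccc2)c1OCc1ccc(OCc2ccccc2)cc1 | intermediate
23 | (2S,3R)-7-(benzyloxy)-2-[4-(benzyloxy)phenyl]-3-[3,5-bis(benzyloxy)phenyl]-5-bromo-2,3-dihydrobenzofuran (cis) | Brc1cc(OCc2ccccc2)c2c(c1)[C@@H](c1cc(OCc3ccccc3)cc(OCc3ccccc3)c1)[C@@H](c1ccc(OCc3ccccc3)cc1)O2 | intermediate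
24 | (2R,3R)-7-(benzyloxy)-2-[4-(benzyloxy)phenyl]-3-[3,5-bis(benzyloxy)phenyl]-5-bromo-2,3-dihydrobenzofuran (trans) | Brc1cc(OCc2ccccc2)c2c(c1)[C@@H](c1cc(OCc3ccccc3)cc(OCc3ccccc3)c1)[C@H](c1ccc(OCc3ccccc3)cc1)O2 | intermediate
25 | {(2R,3R)-7-(benzyloxy)-2-[4-(benzyloxy)phenyl]-3-[3,5-bis(benzyloxy)phenyl]-2,3-dihydrobenzofuran-5-yl}lithium (not isolated) | [Li]c1cc(OCc2ccccc2)c2c(c1)[C@@H](c1cc(OCc3ccccc3)cc(OCc3ccccc3)c1)[C@H](c1ccc(OCc3ccccc3)cc1)O2 | intermediate
26 | chloro{(2R,3R)-7-(benzyloxy)-2-[4-(benzyloxy)phenyl]-3-[3,5-bis(benzyloxy)phenyl]-2,3-dihydrobenzofuran-5-yl}zinc (not isolated) | Cl[Zn]c1cc(OCc2ccccc2)c2c(c1)[C@@H](c1cc(OCc3ccccc3)cc(OCc3ccccc3)c1)[C@H](c1ccc(OCc3ccccc3)cc1)O2 | intermediate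
27 | 4-[(2S,3S)-6-(benzyloxy)-4-[(E)-4-(benzyloxy)styryl]-3-{(2R,3R)-7-(benzyloxy)-2-[4-(benzyloxy)phenyl]-3-[3,5-bis(benzyloxy)phenyl]-2,3-dihydrobenzofuran-5-yl}-2,3-dihydrobenzofuran-2-yl]phenyl 4-methylbenzenesulfonate | c1ccccc1COc1ccc(/C=C/c2cc(OCc5ccccc5)cc3c2[C@H](c2cc(OCc5ccccc5)c4c(c2)[C@@H](c2cc(OCc5ccccc5)cc(OCc5ccccc5)c2)[C@H](c2ccc(OCc5ccccc5)cc2)O4)[C@@H](c2ccc(OS(=O)(=O)c5ccc(C)cc5)cc2)O3)cc1 | intermediate
28 | 4-[(2S,3S)-6-(benzyloxy)-4-[(E)-4-(benzyloxy)styryl]-3-{(2R,3R)-7-(benzyloxy)-2-[4-(benzyloxy)phenyl]-3-[3,5-bis(benzyloxy)phenyl]-2,3-dihydrobenzofuran-5-yl}-2,3-dihydrobenzofuran-2-yl]phenol | c1ccccc1COc1ccc(/C=C/c2cc(OCc5ccccc5)cc3c2[C@H](c2cc(OCc5ccccc5)c4c(c2)[C@@H](c2cc(OCc5ccccc5)cc(OCc5ccccc5)c2)[C@H](c2ccc(OCc5ccccc5)cc2)O4)[C@@H](c2ccc(O)cc2)O3)cc1 | intermediate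
29 | (2S,3S)-3-[(2R,3R)-3-(3,5-dihydroxyphenyl)-7-hydroxy-2-(4-hydroxyphenyl)-2,3-dihydrobenzofuran-5-yl]-2-(4-hydroxyphenyl)-4-[(E)-2-(4-hydroxyphenyl)ethenyl]-2,3-dihydrobenzofuran-6-ol (CNP0172909.1) | Oc1ccc(/C=C/c2cc(O)cc3c2[C@H](c2cc(O)c4c(c2)[C@@H](c2cc(O)cc(O)c2)[C@H](c2ccc(O)cc2)O4)[C@@H](c2ccc(O)cc2)O3)cc1 | target

## Step count and least certain steps

Total: 18 steps. Longest linear sequence: 10 steps, from 1 through steps 1 to 4, 6 to 8 and 16 to 18. The branch from 13 through steps 9 to 15 and then 16 to 18 is equally long.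

**Step 4 (key step).** The triflate ortho to the migrating carbon may slow the shift of ring B. Solvolysis at C3 by methanol, or elimination to the flavone, could then overtake the rearrangement. Prolonged acid could also open the C2–O1 bond and erode the S centre. The fallback keeps the same bond changes but replaces the iodine oxidation by a Wolff ring contraction. It sets out from 4, which is converted by detrifluoroacetylative diazo transfer (LiN(SiMe3)2 and CF3CO2CH2CF3 at −78 °C, then MsN3, Et3N) into (2R)-7-(benzyloxy)-3-diazo-4-oxo-2-[4-(tosyloxy)phenyl]chroman-5-yl trifluoromethanesulfonate F1, which has the same spatial arrangement at C2 as 4. Photolysis of F1 in methanol expels nitrogen, ring B migrates to the carbene carbon, and the ketene is trapped as the methyl ester. Brief equilibration of C3 with DBU should give the trans ester, and the route is rejoined at 7.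

**Step 16.** The stabilised, hindered C3 radical is released quickly by the zinc-reduced nickel catalyst. It may dimerise or be reduced before aryl-nickel captures it, facial selectivity at C3 may be incomplete, and the basic arylzinc, made in excess from an advanced fragment, is partly wasted. The fallback replaces the organozinc and the redox-active ester by a light-driven dual catalysis that releases the radical slowly. It sets out from acid 11 and bromide 24, which are coupled directly with Ir[dF(CF3)ppy]2(dtbbpy)PF6, NiCl2·glyme, 4,4'-di-tert-butyl-2,2'-bipyridine and Cs2CO3 in DMF under blue light, and it comes back to the route at 27. It makes no new compound (F0).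

**Step 15.** During the equilibration the benzylic cation may lose the C3' proton to give a triarylethene, or may alkylate another molecule, instead of reclosing. The fallback separates opening and closing. It sets out from 23, which is opened by ionic hydrogenation (Et3SiH, CF3CO2H, −20 °C) to 2-(benzyloxy)-6-{(1R)-1-[3,5-bis(benzyloxy)phenyl]-2-[4-(benzyloxy)phenyl]ethyl}-4-bromophenol F2, with C3' intact. DDQ then abstracts hydride from the 4-benzyloxybenzyl CH2, and the phenol closes the ring trans to ring E under the control of C3', rejoining the route at 24. This closure shares the oxidation risk noted for Alternative 2, reduced here by the electron-poor bromophenol.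

**Step 18.** With ring D now a free 4-hydroxyphenyl group, BCl3 may ionise the C2–O1 bond, leading to ring opening or epimerisation at C2. Benzyl cations may also escape the scavenger and alkylate the resorcinol ring E. The fallback reverses the order of the last two steps so that the Lewis acid meets ring D while it is still electron-poor. It sets out from 27, which is debenzylated with BCl3 and pentamethylbenzene at −78 °C to 4-[(2S,3S)-3-[(2R,3R)-3-(3,5-dihydroxyphenyl)-7-hydroxy-2-(4-hydroxyphenyl)-2,3-dihydrobenzofuran-5-yl]-6-hydroxy-4-[(E)-4-hydroxystyryl]-2,3-dihydrobenzofuran-2-yl]phenyl 4-methylbenzenesulfonate F3. The tosylate is then cleaved with degassed KOH in methanol under argon, which arrives at 29.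

## Further compounds

F1 | step 4 | (2R)-7-(benzyloxy)-3-diazo-4-oxo-2-[4-(tosyloxy)phenyl]chroman-5-yl trifluoromethanesulfonate | O=C1C(=[N+]=[N-])[C@@H](c2ccc(OS(=O)(=O)c3ccc(C)cc3)cc2)Oc2cc(OCc3ccccc3)cc(OS(=O)(=O)C(F)(F)F)c12
F0 | step 16 | none | none
F2 | step 15 | 2-(benzyloxy)-6-{(1R)-1-[3,5-bis(benzyloxy)phenyl]-2-[4-(benzyloxy)phenyl]ethyl}-4-bromophenol | Oc1c(OCc2ccccc2)cc(Br)cc1[C@@H](c1cc(OCc2ccccc2)cc(OCc2ccccc2)c1)Cc1ccc(OCc2ccccc2)cc1
F3 | step 18 | 4-[(2S,3S)-3-[(2R,3R)-3-(3,5-dihydroxyphenyl)-7-hydroxy-2-(4-hydroxyphenyl)-2,3-dihydrobenzofuran-5-yl]-6-hydroxy-4-[(E)-4-hydroxystyryl]-2,3-dihydrobenzofuran-2-yl]phenyl 4-methylbenzenesulfonate | Oc1ccc(/C=C/c2cc(O)cc3c2[C@H](c2cc(O)c4c(c2)[C@@H](c2cc(O)cc(O)c2)[C@H](c2ccc(O)cc2)O4)[C@@H](c2ccc(OS(=O)(=O)c5ccc(C)cc5)cc2)O3)cc1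
A1 | alternative 1 | 2-{(1R,2R)-2-[3-(benzyloxy)-5-(1,3-dioxolan-2-yl)-2-(methoxymethoxy)phenyl]-1-[4-(benzyloxy)phenyl]-2-[3,5-bis(benzyloxy)phenyl]ethyl}-4,4,5,5-tetramethyl-1,3,2-dioxaborolane | O1CCOC1c1cc(OCc5ccccc5)c(OCOC)c(c1)[C@@H](c1cc(OCc5ccccc5)cc(OCc5ccccc5)c1)[C@H](c1ccc(OCc5ccccc5)cc1)B1OC(C)(C)C(C)(C)O1
A2 | alternative 1 | (E)-2-[3,5-bis(benzyloxy)styryl]-4,4,5,5-tetramethyl-1,3,2-dioxaborolane | CC1(C)OB(/C=C/c2cc(OCc3ccccc3)cc(OCc3ccccc3)c2)OC1(C)C
A3 | alternative 1 | 2-[3-(benzyloxy)-5-bromo-4-(methoxymethoxy)phenyl]-1,3-dioxolane | COCOc1c(Br)cc(C2OCCO2)cc1OCc1ccccc1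
A4 | alternative 1 | [4-(benzyloxy)phenyl]lithium | [Li]c1ccc(OCc2ccccc2)cc1
A5 | alternative 2 | (2R,3R)-7-(benzyloxy)-2-[4-(benzyloxy)phenyl]-3-[3,5-bis(benzyloxy)phenyl]-2,3-dihydrobenzofuran-5-carbaldehyde | O=Cc1cc(OCc5ccccc5)c2c(c1)[C@@H](c1cc(OCc5ccccc5)cc(OCc5ccccc5)c1)[C@H](c1ccc(OCc5ccccc5)cc1)O2
A6 | alternative 2 | 3-(benzyloxy)-5-{(1R)-1-[3,5-bis(benzyloxy)phenyl]-2-[4-(benzyloxy)phenyl]ethyl}-4-hydroxybenzaldehyde | O=Cc1cc(OCc5ccccc5)c(O)c(c1)[C@@H](c1cc(OCc5ccccc5)cc(OCc5ccccc5)c1)Cc1ccc(OCc5ccccc5)cc1
A7 | alternative 3 | hepta-O-benzyl ether of 29 | c5ccccc5COc1ccc(/C=C/c2cc(OCc5ccccc5)cc3c2[C@H](c2cc(OCc5ccccc5)c4c(c2)[C@@H](c2cc(OCc5ccccc5)cc(OCc5ccccc5)c2)[C@H](c2ccc(OCc5ccccc5)cc2)O4)[C@@H](c2ccc(OCc5ccccc5)cc2)O3)cc1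
A8 | alternative 3 | 5-(benzyloxy)-3-[(E)-4-(benzyloxy)styryl]-2-{[(2R,3R)-7-(benzyloxy)-2-[4-(benzyloxy)phenyl]-3-[3,5-bis(benzyloxy)phenyl]-2,3-dihydrobenzofuran-5-yl](tosyl)methyl}phenol (mixture at the sulfone carbon) | Oc1cc(OCc5ccccc5)cc(/C=C/c2ccc(OCc5ccccc5)cc2)c1C(S(=O)(=O)c1ccc(C)cc1)c1cc(OCc5ccccc5)c2c(c1)[C@@H](c1cc(OCc5ccccc5)cc(OCc5ccccc5)c1)[C@H](c1ccc(OCc5ccccc5)cc1)O2
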